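## Structural features

The target is an aryltetralin cyclolignan of the lyoniresinol type in which one of the two primary alcohols is a hydrogen sulfate. Ring A is a pentasubstituted benzene with OMe, OH and OMe on C6, C7 and C8 and a single hydrogen on C5. It is fused through C4a and C8a to the saturated ring B (C1 to C4), and C1 carries a 4-hydroxy-3,5-dimethoxyphenyl ring. C1, C2 and C3 are contiguous stereocentres in an all-trans arrangement (1R,2S,3S): the aryl group on C1, CH2OSO3H (C9') on C2 and CH2OH (C9) on C3. The sulfate monoester is the most fragile group (solvolysis in acid, high polarity), both syringyl-type phenols are easily oxidised, and the doubly benzylic C1–H sits peri to the C8 methoxy group. The carbon skeleton is not the real difficulty. The difficulty is the absolute and relative configuration of the stereotriad, together with the distinction between two nearly equivalent hydroxymethyl groups (and two phenols), so that only the C9' oxygen is sulfated. The key step uses the local symmetry of ring A. C6, C7 and C8 with their three oxygens are the three carbons of 1,3-dimethoxyacetone. C8a, C4a and C5 are the ketone carbon, the α-carbon and the formyl carbon of a 2-formylcyclohexanone. Ring A can therefore be annulated last onto a cyclohexanone in which C1 to C3 have already been set by six-membered-ring stereocontrol.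

## Logic of the disconnections

**25 ⇒ 23 (through 24).** The three benzyl–oxygen bonds (on O4', O7 and O9) and the sodium/proton exchange are undone last. All three ethers fall in one neutral hydrogenolysis that a sulfate monoester salt tolerates, so no acid or base touches the finished sulfate. This returns a fully protected, lipophilic compound. The forward step must not be slowed by the anionic group and must not lose sulfate.

**23 ⇒ 21 (through 22).** The S–O9' bond is cut. Sulfation then falls on the only free hydroxyl of the molecule, so no selectivity between C9 and C9' or between alcohol and phenol is needed. The demand is that every other oxygen is capped at that point.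

**21 ⇒ 20 ⇒ 19.** The Si–O9' bond is restored and the benzyl–O7 bond is cut. The C7 phenol appears free in 19 because the annulation creates it, and it is benzylated before the silyl ether is removed. The demand is a silyl ether that is cleaved by fluoride without touching benzyl ethers.

**19 ⇒ 15 + 17.** C5–C6 and C8–C8a are cut. This removes the whole of ring A with its three oxygens and leaves a cyclohexanone and a symmetric three-carbon ketone. No stereocentre is formed or lost, and the symmetry of 17 means there is no regiochemical question. The forward step must form two C–C bonds and aromatise without disturbing C1, which stays α to the ketone until ring A is closed.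

**15 ⇒ 14 ⇒ 13.** The C4a–C5 bond (formyl carbon) and then the Si–O9' bond are cut. Formylation can only persist at C4a, because C1 has no second hydrogen. The silyl ether must survive hot alkoxide later on, which decides its choice.

**13 ⇒ 12 ⇒ 9 + 10 (through 11).** The C2–C9' bond is cut and the C9' oxygen is traced back to silicon. The hydroxymethyl group is introduced as a silylmethyl nucleophile by conjugate addition to an enone, so that C9' arrives differentiated from C9. The demand is addition anti to the C3 substituent and a thermodynamic (equatorial) protonation at C1.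

**9 ⇒ 5 + 8; 5 ⇒ 4; 8 ⇒ 7 ⇒ 6.** The C1–aryl bond is cut, then the C1–I bond, and the pendant ring is traced to a bromophenol. An α-iodoenone and an arylboronate are reliable coupling partners. The demand is a mild coupling that does not epimerise the γ-stereocentre C3.

**4 ⇒ 3 ⇒ 2 ⇒ 1.** The C1=C2 unsaturation is removed, the enol ether is traced to a symmetric 4-substituted cyclohexanone, and the O9–benzyl bond is cut. The only stereogenic event is the choice between two enantiotopic α-methylene groups, and it fixes C3. The demand is a highly enantioselective deprotonation and an oxidation that places the double bond on the side of the enol ether.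

**17 ⇒ 16.** The C7=O bond is taken back to the secondary alcohol. This is a plain oxidation of a cheap glycerol diether.

## Other disconnections considered

**Alternative 1:** Cut C2–C3 and C1–C8a. In the forward direction FeCl3 oxidises two molecules of the sinapoyl imide A1 to phenoxyl radicals, which couple at the carbons α to the carbonyl groups. One quinone methide then tautomerises and its ring attacks the other quinone methide, giving the dihydronaphthalene bis-imide A2.
- In its favour: the complete skeleton, both aromatic rings with the correct oxygenation and the trans C1/C2 relationship arise in one step from a sinapic acid derivative. The blocked 5-positions steer the coupling to the wanted carbons. On step economy and on precedent for the bond-forming step this plan is clearly better than the chosen one.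
- Against it here: the absolute configuration would have to be induced by auxiliaries remote from the coupling carbons. The C3=C4 double bond still has to be reduced with C3 set trans. C9 and C9' emerge at the same oxidation level with the same imide, differing only in conjugation, and two free phenols are present, so sulfation of C9' alone needs a late differentiation.
- Comparison: equal on the relative configuration at C1/C2, better on length, weaker on absolute stereocontrol and on telling C9 from C9'. The chosen plan gives the two oxygens different protecting groups from the moment each is introduced.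

**Alternative 2:** Cut C1–C8a and C1–aryl. BF3·OEt2 ionises the dimethyl acetal of the lactone A3, ring A closes ring B on the oxocarbenium carbon, and the benzylic ether ionises again. The para carbon of 2,6-dimethoxyphenol A4 captures the cation to give the trans-fused lactone A5.
- In its favour: only well-known Friedel–Crafts chemistry is used, the symmetric benzyl ring removes any regiochemical question, the pendant ring comes from a cheap unprotected phenol, and C1 should be set trans to C2 by attack anti to the lactone. In mechanistic precedent it is better than the chosen plan, and in length it is equal or slightly better.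
- Against it here: the lactone ties C9 and C9' together with C9' as the carbonyl, so plain reduction gives a diol with two near-equivalent primary alcohols. A regioselective opening, protection and reduction sequence would be needed before sulfation. Capture of the first cation by A4 before cyclisation would have to be suppressed by staged addition.
- Comparison: equal on the stereotriad, weaker on the differentiation of C9 and C9', stronger on precedent.

**Alternative 3:** Cut C1–C2 and C3–C4. Irradiation of the 2-benzylbenzaldehyde A6 would give the (E,E)-hydroxy-ortho-quinodimethane, which adds endo to the crotonoyl imide A7 on a Ti(OiPr)4–TADDOL template to give the tetralin A8.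
- In its favour: ring B, two C–C bonds and all three stereocentres come from one enantioselective step, the E geometry of A7 translates into the trans C2/C3 relationship, and C9 (imide) and C9' (silyl ether) are differentiated from the start. It is better on convergence and equal to the chosen plan on differentiation.
- Against it here: the extra C4 hydroxyl must be removed by a benzylic deoxygenation in the presence of benzyl ethers. A6 is a pentasubstituted benzaldehyde with its own multistep synthesis. The benzylic hydrogen to be transferred is flanked by a methoxy group, and a β-substituted dienophile with a diaryl-substituted photoenol lies outside the substrates for which the chiral titanium template is established.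
- Comparison: the uncertainty of its key step is about the same as that of the chosen key step. The chosen plan, however, separates the stereochemical problem (solved on a cyclohexanone by known reactions) from the ring-forming risk, whereas here both rest on one step.

Key step: step 13

## Remarks on the chemistry

- Atom labels (C1 to C8a, C9, C9') follow the lignan numbering used above. Names of cyclohexanone intermediates use ring numbering from the carbonyl carbon.
- The configurations of 15 and 19 were checked atom by atom against 25 (aryl on C1 trans to C9' on C2, C9' trans to C9 on C3). They agree, so no structural correction was needed.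
- The C9' oxygen is carried as a triisopropylsilyl ether, not a tert-butyldiphenylsilyl ether. The annulation exposes it to hot alkoxide, toward which tert-butyldiphenylsilyl ethers are the more labile of the two, and both are removed by fluoride.
- Assumption: 4-(hydroxymethyl)cyclohexan-1-one (1) is purchased.
- Assumption: the (R,R)-lithium amide gives the (S)-enol ether 3, by analogy with other 4-substituted cyclohexanones. Should the sense be opposite, the (S,S)-amine is used.

## Route

Step 1
Reactants: 1 4-(hydroxymethyl)cyclohexan-1-one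
Product: 2 4-[(benzyloxy)methyl]cyclohexan-1-one
Conditions: BnOC(=NH)CCl3, TfOH (5 mol %), CH2Cl2/cyclohexane, 0 → 25 °C
Reagents that add atoms: benzyl 2,2,2-trichloroacetimidate, N=C(OCc1ccccc1)C(Cl)(Cl)Cl
Why: Acid-catalysed O-benzylation with a trichloroacetimidate; no strong base is present, so the keto alcohol is etherified directly without enolisation or aldol reaction.

Step 2
Reactants: 2 4-[(benzyloxy)methyl]cyclohexan-1-one
Product: 3 (S)-({4-[(benzyloxy)methyl]cyclohex-1-en-1-yl}oxy)trimethylsilane
Conditions: (R,R)-bis(1-phenylethyl)amine, n-BuLi, LiCl, THF, −78 °C; TMSCl, then 2, −100 → −78 °C (in situ quench)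
Reagents that add atoms: chlorotrimethylsilane, C[Si](C)(C)Cl
Why: Enantioselective deprotonation of a 4-substituted cyclohexanone by a twofold-symmetric chiral lithium amide with internal silyl quench; the base distinguishes the two enantiotopic axial α-hydrogens, and this choice fixes the configuration of C3 (the carbon bearing C9).

Step 3
Reactants: 3 (S)-({4-[(benzyloxy)methyl]cyclohex-1-en-1-yl}oxy)trimethylsilane
Product: 4 (S)-4-[(benzyloxy)methyl]cyclohex-2-en-1-one
Conditions: Pd(OAc)2 (10 mol %), O2 (1 atm), DMSO, 25 °C
Reagents that add atoms: none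
Why: Saegusa–Ito oxidation; divalent palladium attacks the enol ether carbon and β-hydride elimination places the double bond on that same side, so the desymmetrisation is carried into the enone (C1=C2) without touching C3.

Step 4
Reactants: 4 (S)-4-[(benzyloxy)methyl]cyclohex-2-en-1-one
Product: 5 (S)-4-[(benzyloxy)methyl]-2-iodocyclohex-2-en-1-one
Conditions: I2, pyridine/CH2Cl2, 0 → 25 °C
Reagents that add atoms: iodine, II
Why: α-Iodination of an enone by conjugate addition of pyridine, iodination of the enolate and elimination; only C1 can be iodinated, and the neutral medium leaves the γ-stereocentre C3 intact.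

Step 5
Reactants: 6 4-bromo-2,6-dimethoxyphenol
Product: 7 2-(benzyloxy)-5-bromo-1,3-dimethoxybenzene
Conditions: BnBr, K2CO3, DMF, 25 °C
Reagents that add atoms: benzyl bromide, BrCc1ccccc1
Why: Williamson etherification of the phenoxide; the benzyl group will leave with the other benzyl ethers in the last step.

Step 6
Reactants: 7 2-(benzyloxy)-5-bromo-1,3-dimethoxybenzene
Product: 8 2-[4-(benzyloxy)-3,5-dimethoxyphenyl]-4,4,5,5-tetramethyl-1,3,2-dioxaborolane
Conditions: B2pin2, PdCl2(dppf) (3 mol %), KOAc, dioxane, 85 °C
Reagents that add atoms: bis(pinacolato)diboron, CC1(C)OB(OC1(C)C)B1OC(C)(C)C(C)(C)O1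
Why: Miyaura borylation of an electron-rich aryl bromide; acetate as the base avoids premature coupling of the boronate with unreacted bromide.

Step 7
Reactants: 5 (S)-4-[(benzyloxy)methyl]-2-iodocyclohex-2-en-1-one; 8 2-[4-(benzyloxy)-3,5-dimethoxyphenyl]-4,4,5,5-tetramethyl-1,3,2-dioxaborolane
Product: 9 (S)-2-[4-(benzyloxy)-3,5-dimethoxyphenyl]-4-[(benzyloxy)methyl]cyclohex-2-en-1-one
Conditions: PdCl2(dppf) (5 mol %), K3PO4, dioxane/H2O, 50 °C
Reagents that add atoms: none
Why: Suzuki–Miyaura coupling; α-iodoenones add readily to zerovalent palladium and the arylboronate has two free ortho positions, so the C1–aryl bond should form under conditions too mild to deprotonate C3.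

Step 8
Reactants: 9 (S)-2-[4-(benzyloxy)-3,5-dimethoxyphenyl]-4-[(benzyloxy)methyl]cyclohex-2-en-1-one; 10 (chloromethyl)(isopropoxy)dimethylsilane
Product: 12 ({(3R,4S)-2-[4-(benzyloxy)-3,5-dimethoxyphenyl]-4-[(benzyloxy)methyl]-3-[(isopropoxydimethylsilyl)methyl]cyclohex-1-en-1-yl}oxy)trimethylsilane, via Grignard reagent 11 (not isolated)
Conditions: 10, Mg, THF, 25–40 °C; then CuBr·SMe2 (15 mol %), TMSCl, 9, THF, −78 → −30 °C; Et3N, aq. NaHCO3
Reagents that add atoms: chlorotrimethylsilane, C[Si](C)(C)Cl
Why: Copper-catalysed conjugate addition of a silylmethyl Grignard reagent (a hydroxymethyl anion equivalent) with silyl trapping of the enolate; the nucleophile should enter C2 axially on the half-chair face opposite the C3 benzyloxymethyl group, which sets the 2,3-trans relationship.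

Step 9
Reactants: 12 ({(3R,4S)-2-[4-(benzyloxy)-3,5-dimethoxyphenyl]-4-[(benzyloxy)methyl]-3-[(isopropoxydimethylsilyl)methyl]cyclohex-1-en-1-yl}oxy)trimethylsilane
Product: 13 (2R,3R,4S)-2-[4-(benzyloxy)-3,5-dimethoxyphenyl]-4-[(benzyloxy)methyl]-3-(hydroxymethyl)cyclohexan-1-one
Conditions: KF, KHCO3, 30 % H2O2, THF/MeOH, 25 °C; Na2S2O3; then K2CO3, MeOH, 25 °C, argon
Reagents that add atoms: hydrogen peroxide, OO
Why: Tamao–Fleming oxidation turns the C–Si bond into C9'–OH while fluoride and methanol cleave the silyl enol ether; carbonate then equilibrates the α-aryl centre C1 to the all-equatorial ketone, which sets C1 trans to C2 under thermodynamic control.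

Step 10
Reactants: 13 (2R,3R,4S)-2-[4-(benzyloxy)-3,5-dimethoxyphenyl]-4-[(benzyloxy)methyl]-3-(hydroxymethyl)cyclohexan-1-one
Product: 14 (2R,3R,4S)-2-[4-(benzyloxy)-3,5-dimethoxyphenyl]-4-[(benzyloxy)methyl]-3-{[(triisopropylsilyl)oxy]methyl}cyclohexan-1-one
Conditions: TIPSCl, imidazole, DMAP (cat.), DMF, 25 °C
Reagents that add atoms: chlorotriisopropylsilane, CC(C)[Si](Cl)(C(C)C)C(C)C
Why: Silylation of the only hydroxyl group; the bulky trialkylsilyl ether is the most alkoxide-resistant common silyl ether and marks C9' as the oxygen to be unmasked alone later.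

Step 11
Reactants: 14 (2R,3R,4S)-2-[4-(benzyloxy)-3,5-dimethoxyphenyl]-4-[(benzyloxy)methyl]-3-{[(triisopropylsilyl)oxy]methyl}cyclohexan-1-one
Product: 15 (2R,3R,4S,6Z)-2-[4-(benzyloxy)-3,5-dimethoxyphenyl]-4-[(benzyloxy)methyl]-6-(hydroxymethylidene)-3-{[(triisopropylsilyl)oxy]methyl}cyclohexan-1-one
Conditions: NaH, HCO2Et, EtOH (cat.), THF, 0 → 25 °C, argon; AcOH, H2O
Reagents that add atoms: ethyl formate, CCOC=O
Why: Claisen formylation; only C4a has the two hydrogens needed to end as the stabilised hydroxymethylene enolate, acylation at C1 is reversible, and C1 stays in (or returns to) the equatorial configuration under the basic conditions.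

Step 12
Reactants: 16 1,3-dimethoxypropan-2-ol
Product: 17 1,3-dimethoxypropan-2-one
Conditions: (COCl)2, DMSO, CH2Cl2, −78 °C; Et3N, −78 → 0 °C; distillation
Reagents that add atoms: none
Why: Swern oxidation of a secondary alcohol; the non-aqueous work-up suits a small, water-miscible ketone.

Step 13
Reactants: 15 (2R,3R,4S,6Z)-2-[4-(benzyloxy)-3,5-dimethoxyphenyl]-4-[(benzyloxy)methyl]-6-(hydroxymethylidene)-3-{[(triisopropylsilyl)oxy]methyl}cyclohexan-1-one; 17 1,3-dimethoxypropan-2-one
Product: 19 (1R,2S,3S)-1-[4-(benzyloxy)-3,5-dimethoxyphenyl]-3-[(benzyloxy)methyl]-6,8-dimethoxy-2-{[(triisopropylsilyl)oxy]methyl}-1,2,3,4-tetrahydronaphthalen-7-ol, via ene-dione 18 (not isolated)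
Conditions: 17 (4 equiv, slow addition), KOtBu (3 equiv), t-BuOH/THF, 25 → 65 °C, argon; AcOH, H2O
Reagents that add atoms: none
Why: Proposed new method: tert-butoxide enolises 17, whose α-carbon C6 adds to the formyl carbon C5 of 15 and expels hydroxide (net aldol condensation) to give the ene-dione 18; the second α-carbon C8, as the C7 enolate, then attacks the ring ketone C8a, loss of the C8a hydroxyl by E1cB elimination follows, and tautomerisation of the C7 dienone gives the phenoxide, an irreversible end point that should draw the reversible aldol equilibria forward. The closest known reaction type is the base-mediated [3+3] phenol synthesis from 2-hydroxymethylene ketones and acetonedicarboxylates or 1,3-disubstituted acetones; what is new is the less acidic bis-α-alkoxy ketone as the three-carbon partner. Ring A is closed in a 6-(enolendo)-exo-trig aldol, a geometrically favoured mode. No stereocentre is formed. Regioselectivity is not at issue, because 17 is symmetric and C5 is the only aldehyde-like carbon, so both orders of bond formation lead to the same ring. The step needs C1 to stay trans to C2: C1 can epimerise only while C8a is a ketone, where the all-equatorial arrangement set in step 9 is the minimum, and once C8a is a carbinol or aromatic carbon C1–H is no longer acidic. The non-nucleophilic alkoxide in tert-butanol is chosen to suppress retro-Claisen loss of the formyl group, slow addition limits self-condensation of 17, and argon protects the electron-rich phenoxide, while the silyl and benzyl ethers are inert to the base.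

Step 14
Reactants: 19 (1R,2S,3S)-1-[4-(benzyloxy)-3,5-dimethoxyphenyl]-3-[(benzyloxy)methyl]-6,8-dimethoxy-2-{[(triisopropylsilyl)oxy]methyl}-1,2,3,4-tetrahydronaphthalen-7-ol
Product: 20 {[(1R,2S,3S)-7-(benzyloxy)-1-[4-(benzyloxy)-3,5-dimethoxyphenyl]-3-[(benzyloxy)methyl]-6,8-dimethoxy-1,2,3,4-tetrahydronaphthalen-2-yl]methoxy}triisopropylsilane
Conditions: BnBr, K2CO3, DMF, 40 °C
Reagents that add atoms: benzyl bromide, BrCc1ccccc1
Why: Williamson etherification of the hindered but acidic 2,6-dimethoxyphenol; capping C7–OH ensures that the later sulfation meets a single hydroxyl group.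

Step 15
Reactants: 20 {[(1R,2S,3S)-7-(benzyloxy)-1-[4-(benzyloxy)-3,5-dimethoxyphenyl]-3-[(benzyloxy)methyl]-6,8-dimethoxy-1,2,3,4-tetrahydronaphthalen-2-yl]methoxy}triisopropylsilane
Product: 21 [(1R,2S,3S)-7-(benzyloxy)-1-[4-(benzyloxy)-3,5-dimethoxyphenyl]-3-[(benzyloxy)methyl]-6,8-dimethoxy-1,2,3,4-tetrahydronaphthalen-2-yl]methanol
Conditions: TBAF, THF, 25 °C
Reagents that add atoms: none
Why: Fluoride cleavage of a primary silyl ether, driven by the Si–F bond; benzyl and methyl ethers are untouched, so only the C9' hydroxyl is released.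

Step 16
Reactants: 21 [(1R,2S,3S)-7-(benzyloxy)-1-[4-(benzyloxy)-3,5-dimethoxyphenyl]-3-[(benzyloxy)methyl]-6,8-dimethoxy-1,2,3,4-tetrahydronaphthalen-2-yl]methanol
Product: 23 sodium [(1R,2S,3S)-7-(benzyloxy)-1-[4-(benzyloxy)-3,5-dimethoxyphenyl]-3-[(benzyloxy)methyl]-6,8-dimethoxy-1,2,3,4-tetrahydronaphthalen-2-yl]methyl sulfate, via pyridinium sulfate 22 (not isolated)
Conditions: SO3·pyridine, pyridine, 25 °C; then aq. NaHCO3
Reagents that add atoms: sulfur trioxide–pyridine complex, O=S(=O)([O-])[n+]1ccccc1; sodium hydrogencarbonate, [Na+].OC([O-])=O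
Why: O-Sulfation of a primary alcohol with an amine–sulfur trioxide complex; the complex does not sulfonate the arenes, and exchange to the sodium salt removes pyridinium, which would otherwise inhibit the following hydrogenolysis.

Step 17
Reactants: 23 sodium [(1R,2S,3S)-7-(benzyloxy)-1-[4-(benzyloxy)-3,5-dimethoxyphenyl]-3-[(benzyloxy)methyl]-6,8-dimethoxy-1,2,3,4-tetrahydronaphthalen-2-yl]methyl sulfate
Product: 25 [(1R,2S,3S)-7-hydroxy-1-(4-hydroxy-3,5-dimethoxyphenyl)-3-(hydroxymethyl)-6,8-dimethoxy-1,2,3,4-tetrahydronaphthalen-2-yl]methyl hydrogen sulfate, via sodium sulfate 24 (not isolated)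
Conditions: H2 (1 atm), Pd(OH)2 on carbon, MeOH/THF/H2O, 25 °C; then 0.1 M HCl (1.0 equiv), 0 °C, reversed-phase desalting
Reagents that add atoms: none
Why: Hydrogenolysis of two aryl benzyl ethers and one alkyl benzyl ether under neutral conditions, which sulfate monoester salts tolerate; the C1–aryl and ring C–C bonds are not cleaved, and brief cold acidification gives the free hydrogen sulfate.

## Compound list

1 | 4-(hydroxymethyl)cyclohexan-1-one | O=C1CCC(CO)CC1 | starting material
2 | 4-[(benzyloxy)methyl]cyclohexan-1-one | O=C1CCC(COCc2ccccc2)CC1 | intermediate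
3 | (S)-({4-[(benzyloxy)methyl]cyclohex-1-en-1-yl}oxy)trimethylsilane | C[Si](C)(C)OC1=CC[C@@H](COCc2ccccc2)CC1 | intermediate
4 | (S)-4-[(benzyloxy)methyl]cyclohex-2-en-1-one | O=C1C=C[C@@H](COCc2ccccc2)CC1 | intermediate
5 | (S)-4-[(benzyloxy)methyl]-2-iodocyclohex-2-en-1-one | O=C1CC[C@H](COCc2ccccc2)C=C1I | intermediate
6 | 4-bromo-2,6-dimethoxyphenol | COc1cc(Br)cc(OC)c1O | starting material
7 | 2-(benzyloxy)-5-bromo-1,3-dimethoxybenzene | COc1cc(Br)cc(OC)c1OCc1ccccc1 | intermediate
8 | 2-[4-(benzyloxy)-3,5-dimethoxyphenyl]-4,4,5,5-tetramethyl-1,3,2-dioxaborolane | COc1cc(B2OC(C)(C)C(C)(C)O2)cc(OC)c1OCc1ccccc1 | intermediate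
9 | (S)-2-[4-(benzyloxy)-3,5-dimethoxyphenyl]-4-[(benzyloxy)methyl]cyclohex-2-en-1-one | COc1cc(C2=C[C@@H](COCc3ccccc3)CCC2=O)cc(OC)c1OCc1ccccc1 | intermediate
10 | (chloromethyl)(isopropoxy)dimethylsilane | CC(C)O[Si](C)(C)CCl | starting material
11 | [(isopropoxydimethylsilyl)methyl]magnesium chloride | CC(C)O[Si](C)(C)C[Mg]Cl | intermediate
12 | ({(3R,4S)-2-[4-(benzyloxy)-3,5-dimethoxyphenyl]-4-[(benzyloxy)methyl]-3-[(isopropoxydimethylsilyl)methyl]cyclohex-1-en-1-yl}oxy)trimethylsilane | COc1cc(C2=C(O[Si](C)(C)C)CC[C@H](COCc3ccccc3)[C@H]2C[Si](C)(C)OC(C)C)cc(OC)c1OCc1ccccc1 | intermediate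
13 | (2R,3R,4S)-2-[4-(benzyloxy)-3,5-dimethoxyphenyl]-4-[(benzyloxy)methyl]-3-(hydroxymethyl)cyclohexan-1-one | COc1cc([C@@H]2C(=O)CC[C@H](COCc3ccccc3)[C@H]2CO)cc(OC)c1OCc1ccccc1 | intermediate
14 | (2R,3R,4S)-2-[4-(benzyloxy)-3,5-dimethoxyphenyl]-4-[(benzyloxy)methyl]-3-{[(triisopropylsilyl)oxy]methyl}cyclohexan-1-one | COc1cc([C@@H]2C(=O)CC[C@H](COCc3ccccc3)[C@H]2CO[Si](C(C)C)(C(C)C)C(C)C)cc(OC)c1OCc1ccccc1 | intermediate
15 | (2R,3R,4S,6Z)-2-[4-(benzyloxy)-3,5-dimethoxyphenyl]-4-[(benzyloxy)methyl]-6-(hydroxymethylidene)-3-{[(triisopropylsilyl)oxy]methyl}cyclohexan-1-one | COc1cc([C@@H]2C(=O)/C(=C\O)C[C@H](COCc3ccccc3)[C@H]2CO[Si](C(C)C)(C(C)C)C(C)C)cc(OC)c1OCc1ccccc1 | intermediate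
16 | 1,3-dimethoxypropan-2-ol | COCC(O)COC | starting material
17 | 1,3-dimethoxypropan-2-one | COCC(=O)COC | intermediate
18 | (2R,3R,4S,6Z)-2-[4-(benzyloxy)-3,5-dimethoxyphenyl]-4-[(benzyloxy)methyl]-6-(2,4-dimethoxy-3-oxobutylidene)-3-{[(triisopropylsilyl)oxy]methyl}cyclohexan-1-one (both epimers at the methoxy-bearing side-chain carbon) | COCC(=O)C(OC)/C=C1/C[C@H](COCc2ccccc2)[C@@H](CO[Si](C(C)C)(C(C)C)C(C)C)[C@H](c2cc(OC)c(OCc3ccccc3)c(OC)c2)C1=O | intermediate
19 | (1R,2S,3S)-1-[4-(benzyloxy)-3,5-dimethoxyphenyl]-3-[(benzyloxy)methyl]-6,8-dimethoxy-2-{[(triisopropylsilyl)oxy]methyl}-1,2,3,4-tetrahydronaphthalen-7-ol | COc1cc([C@@H]2c3c(cc(OC)c(O)c3OC)C[C@H](COCc3ccccc3)[C@H]2CO[Si](C(C)C)(C(C)C)C(C)C)cc(OC)c1OCc1ccccc1 | intermediate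
20 | {[(1R,2S,3S)-7-(benzyloxy)-1-[4-(benzyloxy)-3,5-dimethoxyphenyl]-3-[(benzyloxy)methyl]-6,8-dimethoxy-1,2,3,4-tetrahydronaphthalen-2-yl]methoxy}triisopropylsilane | COc1cc([C@@H]2c3c(cc(OC)c(OCc4ccccc4)c3OC)C[C@H](COCc3ccccc3)[C@H]2CO[Si](C(C)C)(C(C)C)C(C)C)cc(OC)c1OCc1ccccc1 | intermediate
21 | [(1R,2S,3S)-7-(benzyloxy)-1-[4-(benzyloxy)-3,5-dimethoxyphenyl]-3-[(benzyloxy)methyl]-6,8-dimethoxy-1,2,3,4-tetrahydronaphthalen-2-yl]methanol | COc1cc([C@@H]2c3c(cc(OC)c(OCc4ccccc4)c3OC)C[C@H](COCc3ccccc3)[C@H]2CO)cc(OC)c1OCc1ccccc1 | intermediate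
22 | pyridinium [(1R,2S,3S)-7-(benzyloxy)-1-[4-(benzyloxy)-3,5-dimethoxyphenyl]-3-[(benzyloxy)methyl]-6,8-dimethoxy-1,2,3,4-tetrahydronaphthalen-2-yl]methyl sulfate | COc1cc([C@@H]2c3c(cc(OC)c(OCc4ccccc4)c3OC)C[C@H](COCc3ccccc3)[C@H]2COS(=O)(=O)[O-])cc(OC)c1OCc1ccccc1.c1cc[nH+]cc1 | intermediate
23 | sodium [(1R,2S,3S)-7-(benzyloxy)-1-[4-(benzyloxy)-3,5-dimethoxyphenyl]-3-[(benzyloxy)methyl]-6,8-dimethoxy-1,2,3,4-tetrahydronaphthalen-2-yl]methyl sulfate | COc1cc([C@@H]2c3c(cc(OC)c(OCc4ccccc4)c3OC)C[C@H](COCc3ccccc3)[C@H]2COS(=O)(=O)[O-])cc(OC)c1OCc1ccccc1.[Na+] | intermediate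
24 | sodium [(1R,2S,3S)-7-hydroxy-1-(4-hydroxy-3,5-dimethoxyphenyl)-3-(hydroxymethyl)-6,8-dimethoxy-1,2,3,4-tetrahydronaphthalen-2-yl]methyl sulfate | COc1cc([C@@H]2c3c(cc(OC)c(O)c3OC)C[C@H](CO)[C@H]2COS(=O)(=O)[O-])cc(OC)c1O.[Na+] | intermediate
25 | [(1R,2S,3S)-7-hydroxy-1-(4-hydroxy-3,5-dimethoxyphenyl)-3-(hydroxymethyl)-6,8-dimethoxy-1,2,3,4-tetrahydronaphthalen-2-yl]methyl hydrogen sulfate | COc1cc([C@@H]2c3c(cc(OC)c(O)c3OC)C[C@H](CO)[C@H]2COS(=O)(=O)O)cc(OC)c1O | target

## Step count and least certain steps

Total: 17 steps. Longest linear sequence: 14 steps (steps 1–4, 7–11 and 13–17). Steps 5–6 and step 12 are short side branches.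

**Step 13 (key step, proposed new method).** The most likely failure is that the first C–C bond forms too slowly. Compound 15 is fully ionised to its enolate under the base while 17 is only partly enolised, so loss of the formyl group from 15 by retro-Claisen cleavage and self-condensation of 17 may take over.
Fallback with known chemistry, setting out from 15 and returning at 20:
- 15 is condensed with dimethyl 3-oxopentanedioate (NaOMe, MeOH, 25 → 50 °C), the established partner of this [3+3] phenol synthesis, to give the phenol diester F1 (CO2Me on C6 and C8, OH on C7).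
- Benzylation (BnBr, Cs2CO3, DMF) gives the benzyl ether diester F2.
- LiAlH4 (THF, 0 °C) gives the bis(hydroxymethyl) compound F3.
- MnO2 (CH2Cl2) gives the dialdehyde F4.
- Baeyer–Villiger oxidation (mCPBA, NaHCO3, CH2Cl2) gives the bis-formate F5.
- Methanolysis (K2CO3, MeOH) gives the diphenol F6.
- Methylation (MeI, K2CO3, acetone) returns to the route at 20.

**Step 8.** The most likely failure is poor facial selectivity, through attack syn to the C3 substituent assisted by coordination of the benzyloxy oxygen, or sluggish addition of the bulky silylmethyl nucleophile to the α-aryl, γ-branched enone.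
Fallback setting out from 9 and returning at 13:
- Vinylmagnesium bromide with CuBr·SMe2 (cat.) in THF at −40 °C, then aqueous NH4Cl, gives the 3-vinyl ketone F7.
- Lemieux–Johnson cleavage (OsO4 cat., NaIO4, 2,6-lutidine, dioxane/H2O) gives the keto aldehyde F8.
- In F8, C2 is α to the aldehyde and C1 is α to the ketone, so DBU (CH2Cl2, argon) equilibrates both to the all-equatorial isomer whatever the kinetic selectivity of the addition.
- Chemoselective reduction of the aldehyde (NaBH(OAc)3, benzene, 25 °C) returns to the route at 13.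

**Step 2.** The most likely failure is incomplete discrimination of the enantiotopic α-hydrogens, which would leave the whole series enantiomerically impure.
Fallback setting out from 13 and returning at 13:
- The scalemic alcohol 13 is esterified with (1S)-camphanic chloride (pyridine, DMAP, CH2Cl2) to the camphanate ester F9.
- F9 is freed from the minor diastereomeric ester by crystallisation or chromatography.
- K2CO3 in MeOH under argon then returns enantiomerically pure 13.
The same sequence serves as a classical resolution if the deprotonation has to be run with an achiral amide.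

**Step 17.** The most likely failure is slow or incomplete hydrogenolysis of three benzyl ethers on an ionic, poorly soluble substrate, or partial loss of sulfate through acid formed at the catalyst surface.
Fallback setting out from 21 and returning at 24:
- The alkoxide of 21 (NaHMDS, THF, −78 °C) is treated with neopentyl chlorosulfate to give the neutral neopentyl sulfate diester F10.
- Hydrogenolysis (H2, Pd/C, EtOAc/MeOH) gives the debenzylated diester F11.
- NaN3 in DMF at 70 °C removes the neopentyl group by substitution at its carbon and returns to the route at 24, which is acidified as in step 17.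

## Further compounds

F1 | step 13 | dimethyl (1R,2S,3S)-1-[4-(benzyloxy)-3,5-dimethoxyphenyl]-3-[(benzyloxy)methyl]-7-hydroxy-2-{[(triisopropylsilyl)oxy]methyl}-1,2,3,4-tetrahydronaphthalene-6,8-dicarboxylate (configuration at C1–C3 as in 19) | COc1cc([C@@H]2c3c(cc(C(=O)OC)c(O)c3C(=O)OC)C[C@H](COCc3ccccc3)[C@H]2CO[Si](C(C)C)(C(C)C)C(C)C)cc(OC)c1OCc1ccccc1
F2 | step 13 | 7-O-benzyl ether of F1 | COc1cc([C@@H]2c3c(cc(C(=O)OC)c(OCc4ccccc4)c3C(=O)OC)C[C@H](COCc3ccccc3)[C@H]2CO[Si](C(C)C)(C(C)C)C(C)C)cc(OC)c1OCc1ccccc1
F3 | step 13 | 6,8-bis(hydroxymethyl) analogue of F2 | COc1cc([C@@H]2c3c(cc(CO)c(OCc4ccccc4)c3CO)C[C@H](COCc3ccccc3)[C@H]2CO[Si](C(C)C)(C(C)C)C(C)C)cc(OC)c1OCc1ccccc1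
F4 | step 13 | 6,8-dicarbaldehyde analogue of F2 | COc1cc([C@@H]2c3c(cc(C=O)c(OCc4ccccc4)c3C=O)C[C@H](COCc3ccccc3)[C@H]2CO[Si](C(C)C)(C(C)C)C(C)C)cc(OC)c1OCc1ccccc1
F5 | step 13 | 6,8-bis(formyloxy) analogue of F2 | COc1cc([C@@H]2c3c(cc(OC=O)c(OCc4ccccc4)c3OC=O)C[C@H](COCc3ccccc3)[C@H]2CO[Si](C(C)C)(C(C)C)C(C)C)cc(OC)c1OCc1ccccc1
F6 | step 13 | 6,8-dihydroxy analogue of F2 (7-benzyloxy-6,8-diol) | COc1cc([C@@H]2c3c(cc(O)c(OCc4ccccc4)c3O)C[C@H](COCc3ccccc3)[C@H]2CO[Si](C(C)C)(C(C)C)C(C)C)cc(OC)c1OCc1ccccc1
F7 | step 8 | 2-[4-(benzyloxy)-3,5-dimethoxyphenyl]-4-[(benzyloxy)methyl]-3-vinylcyclohexan-1-one (all-trans, ring configuration as in 13) | COc1cc([C@@H]2C(=O)CC[C@H](COCc3ccccc3)[C@H]2C=C)cc(OC)c1OCc1ccccc1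
F8 | step 8 | 2-[4-(benzyloxy)-3,5-dimethoxyphenyl]-6-[(benzyloxy)methyl]-3-oxocyclohexane-1-carbaldehyde (all-trans, ring configuration as in 13) | COc1cc([C@@H]2C(=O)CC[C@H](COCc3ccccc3)[C@H]2C=O)cc(OC)c1OCc1ccccc1
F9 | step 2 | (1S,4R)-camphanate ester of 13 at the C9' oxygen | COc1cc([C@@H]2C(=O)CC[C@H](COCc3ccccc3)[C@H]2COC(=O)[C@@]23CC[C@@](C)(C(=O)O2)C3(C)C)cc(OC)c1OCc1ccccc1
F10 | step 17 | neopentyl [(1R,2S,3S)-7-(benzyloxy)-1-[4-(benzyloxy)-3,5-dimethoxyphenyl]-3-[(benzyloxy)methyl]-6,8-dimethoxy-1,2,3,4-tetrahydronaphthalen-2-yl]methyl sulfate | COc1cc([C@@H]2c3c(cc(OC)c(OCc4ccccc4)c3OC)C[C@H](COCc3ccccc3)[C@H]2COS(=O)(=O)OCC(C)(C)C)cc(OC)c1OCc1ccccc1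
F11 | step 17 | neopentyl [(1R,2S,3S)-7-hydroxy-1-(4-hydroxy-3,5-dimethoxyphenyl)-3-(hydroxymethyl)-6,8-dimethoxy-1,2,3,4-tetrahydronaphthalen-2-yl]methyl sulfate | COc1cc([C@@H]2c3c(cc(OC)c(O)c3OC)C[C@H](CO)[C@H]2COS(=O)(=O)OCC(C)(C)C)cc(OC)c1O
A1 | alternative 1 | (S)-4-benzyl-3-[(E)-3-(4-hydroxy-3,5-dimethoxyphenyl)prop-2-enoyl]oxazolidin-2-one (sinapoyl imide) | COc1cc(/C=C/C(=O)N2C(=O)OC[C@@H]2Cc2ccccc2)cc(OC)c1O
A2 | alternative 1 | trans-1-aryl-1,2-dihydronaphthalene-2,3-dicarboxylic bis-imide | COc1cc([C@@H]2c3c(cc(OC)c(O)c3OC)C=C(C(=O)N3C(=O)OC[C@@H]3Cc3ccccc3)[C@H]2C(=O)N2C(=O)OC[C@@H]2Cc2ccccc2)cc(OC)c1O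
A3 | alternative 2 | trans-4-[4-(benzyloxy)-3,5-dimethoxybenzyl]-3-(dimethoxymethyl)dihydrofuran-2(3H)-one | COc1cc(C[C@@H]2COC(=O)[C@H]2C(OC)OC)cc(OC)c1OCc1ccccc1
A4 | alternative 2 | 2,6-dimethoxyphenol | COc1cccc(OC)c1O
A5 | alternative 2 | trans,trans-1-aryltetralin fused to a trans lactone (carbonyl is C9') | COc1cc([C@@H]2c3c(cc(OC)c(OCc4ccccc4)c3OC)C[C@@H]3COC(=O)[C@@H]23)cc(OC)c1O
A6 | alternative 3 | 4-(benzyloxy)-2-[4-(benzyloxy)-3,5-dimethoxybenzyl]-3,5-dimethoxybenzaldehyde | COc1cc(Cc2c(C=O)cc(OC)c(OCc3ccccc3)c2OC)cc(OC)c1OCc1ccccc1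
A7 | alternative 3 | 3-[(E)-4-(tert-butyldiphenylsilyloxy)but-2-enoyl]oxazolidin-2-one | O=C(/C=C/CO[Si](c1ccccc1)(c1ccccc1)C(C)(C)C)N1CCOC1=O
A8 | alternative 3 | 1-aryl-4-hydroxytetralin with C9 as imide and C9' as silyl ether | COc1cc([C@@H]2c3c(cc(OC)c(OCc4ccccc4)c3OC)[C@H](O)[C@H](C(=O)N3CCOC3=O)[C@H]2CO[Si](c2ccccc2)(c2ccccc2)C(C)(C)C)cc(OC)c1OCc1ccccc1
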